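## Retrosynthetic overview

1. Target 12 ⇐ desilylation and Pd-mediated deallylation of the C18-OTBS / C15-allyl ester 10; the angelate ⇐ mixed-anhydride acylation of the C3-OH of bicycle 8.
2. Bicycle 8 ⇐ one Cp2TiCl radical epoxy-polyene cascade of acyclic epoxide 6: ring A closes first (C4–C5), then ring B (C9–C10), ending in the C8=C17 exocyclic alkene; the conjugated ester stops a third ring.
3. Epoxide 6 ⇐ Katsuki–Sharpless epoxidation (D-tartrate) of the (E)-allylic alcohol 4 ⇐ SeO2 ω-hydroxylation of allyl geranylgeranoate 3.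
4. Ester 3 ⇐ Horner–Wadsworth–Emmons reaction of (5E,9E)-farnesylacetone 1 with phosphonate 2.

Assumption: isomerically defined (5E,9E)-farnesylacetone, allyl diethylphosphonoacetate and angelic acid are bought as such; labdane numbering is used for the bicycles, with C18 the C4 oxymethyl carbon (trans to the C10 methyl, C20).

## Route

Step 1
Reactants: 1 (5E,9E)-farnesylacetone; 2 allyl diethylphosphonoacetate
Product: 3 allyl (2E,6E,10E)-geranylgeranoate
Conditions: 2 (1.5 equiv), NaH (1.4 equiv), THF, 0 °C; then 1, 50 °C, 16 h; SiO2 chromatography removes the minor 2Z isomer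
Reagents that add atoms: 2, allyl diethylphosphonoacetate, C=CCOC(=O)CP(=O)(OCC)OCC
Why: Horner–Wadsworth–Emmons olefination of the methyl ketone by the stabilised phosphonate anion gives mainly the thermodynamically preferred (2E)-enoate (about 4:1), no stereocentre is formed, and the allyl ester is in place from the start as the carboxyl protecting group.

Step 2
Reactants: 3 allyl (2E,6E,10E)-geranylgeranoate
Product: 4 allyl (2E,6E,10E,14E)-16-hydroxygeranylgeranoate
Conditions: SeO2 (0.1 equiv), salicylic acid (0.1 equiv), t-BuOOH (70% aq., 3 equiv), CH2Cl2, 0 °C to rt, stopped at about 60% conversion, 3 recycled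
Reagents that add atoms: tert-butyl hydroperoxide, CC(C)(C)OO (terminal oxidant; the oxygen is passed on through catalytic selenium dioxide, O=[Se]=O)
Why: Sharpless-type catalytic SeO2 allylic oxidation (ene reaction then [2,3]-sigmatropic shift) attacks the (E)-methyl of the most accessible, terminal trisubstituted alkene and gives the (E)-allylic alcohol, while the electron-poor enoate alkene and the allyl group are inert.

Step 3
Reactants: 4 allyl (2E,6E,10E,14E)-16-hydroxygeranylgeranoate
Product: 5 allyl (2E,6E,10E)-13-[(2R,3R)-3-(hydroxymethyl)-3-methyloxiran-2-yl]-3,7,11-trimethyltrideca-2,6,10-trienoate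
Conditions: Ti(OiPr)4 (10 mol%), D-(−)-diethyl tartrate (12 mol%), t-BuOOH (anhydrous, 2 equiv), 4 Å MS, CH2Cl2, −20 °C
Reagents that add atoms: tert-butyl hydroperoxide, CC(C)(C)OO
Why: Katsuki–Sharpless asymmetric epoxidation touches only the allylic-alcohol alkene, and the D-tartrate catalyst delivers oxygen to the face that gives the (2R,3R)-epoxide (mirror image of the (2S,3S) product of L-tartrate) in about 95% ee, which fixes the later C3 centre as R.

Step 4
Reactants: 5 allyl (2E,6E,10E)-13-[(2R,3R)-3-(hydroxymethyl)-3-methyloxiran-2-yl]-3,7,11-trimethyltrideca-2,6,10-trienoate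
Product: 6 allyl (2E,6E,10E)-13-[(2R,3R)-3-(tert-butyldimethylsilyloxymethyl)-3-methyloxiran-2-yl]-3,7,11-trimethyltrideca-2,6,10-trienoate
Conditions: TBSCl (1.2 equiv), imidazole (2.5 equiv), DMF, 0 °C to rt
Reagents that add atoms: tert-butyldimethylsilyl chloride, CC(C)(C)[Si](C)(C)Cl
Why: Standard silylation of the primary alcohol leaves both epoxide stereocentres untouched and keeps the future C18 oxygen apart from the C3 hydroxyl that the cyclisation will release.

Step 5
Reactants: 6 allyl (2E,6E,10E)-13-[(2R,3R)-3-(tert-butyldimethylsilyloxymethyl)-3-methyloxiran-2-yl]-3,7,11-trimethyltrideca-2,6,10-trienoate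
Product: 8 allyl (3R,4S,5S,9R,10S,13E)-18-(tert-butyldimethylsilyloxy)-3-hydroxylabda-8(17),13-dien-15-oate, via Cp2Ti(Cl) C3-alkoxide 7 (not isolated)
Conditions: Cp2TiCl2 (2.5 equiv), Mn dust (8 equiv), THF, rt, the green Cp2TiCl solution added slowly to 6 (0.01 M, degassed); then cold 1 M HCl, brief
Reagents that add atoms: none
Why: Nugent–RajanBabu epoxide opening by trivalent titanium gives the tertiary C4 radical with C3–O retained (3R), which closes ring A and then ring B by 6-endo chair–chair radical cyclisations; the C3–OTi and the larger CH2OTBS group sit equatorial (the latter avoiding the C10 methyl), the (E)-alkenes set the trans ring fusion (5S,10S) and the equatorial C9 side chain (9R), the tertiary C8 radical is trapped by Cp2TiCl and loses a β-hydride from the methyl to give the exocyclic alkene, and the hindered electron-poor enoate is not attacked.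

Step 6
Reactants: 8 allyl (3R,4S,5S,9R,10S,13E)-18-(tert-butyldimethylsilyloxy)-3-hydroxylabda-8(17),13-dien-15-oate; 9 angelic acid
Product: 10 allyl (3R,4S,5S,9R,10S,13E)-3-[(2Z)-2-methylbut-2-enoyloxy]-18-(tert-butyldimethylsilyloxy)labda-8(17),13-dien-15-oate
Conditions: 9 (3 equiv), 2,4,6-trichlorobenzoyl chloride (3 equiv), Et3N (3 equiv), toluene, rt, 2 h; then 8, toluene, 80 °C, 24 h (no DMAP)
Reagents that add atoms: 9, angelic acid, C/C=C(/C)C(=O)O
Why: Yamaguchi-type mixed-anhydride esterification, in which the hindered equatorial C3-OH attacks the unshielded angeloyl carbonyl; without a nucleophilic catalyst there is no addition–elimination path to the tiglate, and O-acylation leaves C3 unchanged.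

Step 7
Reactants: 10 allyl (3R,4S,5S,9R,10S,13E)-3-[(2Z)-2-methylbut-2-enoyloxy]-18-(tert-butyldimethylsilyloxy)labda-8(17),13-dien-15-oate
Product: 11 (3R,4S,5S,9R,10S,13E)-3-[(2Z)-2-methylbut-2-enoyloxy]-18-(tert-butyldimethylsilyloxy)labda-8(17),13-dien-15-oic acid
Conditions: Pd(PPh3)4 (5 mol%), morpholine (5 equiv), THF, rt; pH 4 citrate work-up
Reagents that add atoms: none
Why: Tsuji–Trost deallylation, in which zerovalent palladium ionises only the allyl ester and morpholine captures the allyl fragment; with C18 still silylated the angelate cannot migrate, and it is neither cleaved nor isomerised.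

Step 8
Reactants: 11 (3R,4S,5S,9R,10S,13E)-3-[(2Z)-2-methylbut-2-enoyloxy]-18-(tert-butyldimethylsilyloxy)labda-8(17),13-dien-15-oic acid
Product: 12 (3R,4S,5S,9R,10S,13E)-18-hydroxy-3-[(2Z)-2-methylbut-2-enoyloxy]labda-8(17),13-dien-15-oic acid (CNP0420226.2)
Conditions: HF·pyridine, excess pyridine, THF, 0 °C to rt
Reagents that add atoms: none
Why: Fluoride-driven desilylation of the primary TBS ether in a buffered, mildly acidic medium, which avoids base-promoted 1,3-acyl shift of the angelate to O18, Z-to-E isomerisation and protonation of the exocyclic alkene; no stereocentre is touched.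

## Compound list

1 | (5E,9E)-6,10,14-trimethylpentadeca-5,9,13-trien-2-one ((E,E)-farnesylacetone) | CC(C)=CCC/C(C)=C/CC/C(C)=C/CCC(C)=O | starting material
2 | prop-2-en-1-yl (diethoxyphosphoryl)acetate (allyl diethylphosphonoacetate) | C=CCOC(=O)CP(=O)(OCC)OCC | starting material
3 | prop-2-en-1-yl (2E,6E,10E)-3,7,11,15-tetramethylhexadeca-2,6,10,14-tetraenoate (allyl geranylgeranoate) | CC(C)=CCC/C(C)=C/CC/C(C)=C/CC/C(C)=C/C(=O)OCC=C | intermediate
4 | prop-2-en-1-yl (2E,6E,10E,14E)-16-hydroxy-3,7,11,15-tetramethylhexadeca-2,6,10,14-tetraenoate | OC/C(C)=C/CC/C(C)=C/CC/C(C)=C/CC/C(C)=C/C(=O)OCC=C | intermediate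
5 | prop-2-en-1-yl (2E,6E,10E)-13-[(2R,3R)-3-(hydroxymethyl)-3-methyloxiran-2-yl]-3,7,11-trimethyltrideca-2,6,10-trienoate | OC[C@@]1(C)O[C@@H]1CC/C(C)=C/CC/C(C)=C/CC/C(C)=C/C(=O)OCC=C | intermediate
6 | prop-2-en-1-yl (2E,6E,10E)-13-[(2R,3R)-3-({[tert-butyl(dimethyl)silyl]oxy}methyl)-3-methyloxiran-2-yl]-3,7,11-trimethyltrideca-2,6,10-trienoate | CC(C)(C)[Si](C)(C)OC[C@@]1(C)O[C@@H]1CC/C(C)=C/CC/C(C)=C/CC/C(C)=C/C(=O)OCC=C | intermediate
7 | chlorobis(cyclopentadienyl)titanium C3-alkoxide of 8 (tetravalent titanium; Cp rings drawn σ-bonded) | C=C1CC[C@H]2[C@@](C)(CC[C@@H](O[Ti](Cl)(C3C=CC=C3)C3C=CC=C3)[C@]2(C)CO[Si](C)(C)C(C)(C)C)[C@@H]1CC/C(C)=C/C(=O)OCC=C | intermediate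
8 | prop-2-en-1-yl (3R,4S,5S,9R,10S,13E)-18-{[tert-butyl(dimethyl)silyl]oxy}-3-hydroxylabda-8(17),13-dien-15-oate (ent-labdane; 3-OH equatorial and cis to C20, CH2OTBS trans to C20, H5 and H9 trans to C20) | C=C1CC[C@H]2[C@@](C)(CC[C@@H](O)[C@]2(C)CO[Si](C)(C)C(C)(C)C)[C@@H]1CC/C(C)=C/C(=O)OCC=C | intermediate
9 | (2Z)-2-methylbut-2-enoic acid (angelic acid) | C/C=C(/C)C(=O)O | starting material
10 | prop-2-en-1-yl (3R,4S,5S,9R,10S,13E)-18-{[tert-butyl(dimethyl)silyl]oxy}-3-{[(2Z)-2-methylbut-2-enoyl]oxy}labda-8(17),13-dien-15-oate | C=C1CC[C@H]2[C@@](C)(CC[C@@H](OC(=O)/C(C)=C\C)[C@]2(C)CO[Si](C)(C)C(C)(C)C)[C@@H]1CC/C(C)=C/C(=O)OCC=C | intermediate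
11 | (3R,4S,5S,9R,10S,13E)-18-{[tert-butyl(dimethyl)silyl]oxy}-3-{[(2Z)-2-methylbut-2-enoyl]oxy}labda-8(17),13-dien-15-oic acid | C=C1CC[C@H]2[C@@](C)(CC[C@@H](OC(=O)/C(C)=C\C)[C@]2(C)CO[Si](C)(C)C(C)(C)C)[C@@H]1CC/C(C)=C/C(=O)O | intermediate
12 | (3R,4S,5S,9R,10S,13E)-18-hydroxy-3-{[(2Z)-2-methylbut-2-enoyl]oxy}labda-8(17),13-dien-15-oic acid (CNP0420226.2) | C=C1CC[C@H]2[C@@](C)(CC[C@@H](OC(=O)/C(C)=C\C)[C@]2(C)CO)[C@@H]1CC/C(C)=C/C(=O)O | target

## Step count and risks

Total step count: 8. Longest linear sequence: 8 steps (1 to 12).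

**Step 5 (most likely to fail).** The radical cascade may give a modest yield, the planar C4 radical may not place CH2OTBS equatorial cleanly, and some endocyclic alkene may form. The fallback sets out from 6 and comes back at 8. It replaces the radical cascade by a closed-shell cation–olefin bicyclisation (MeAlCl2, CH2Cl2, −78 °C, then aqueous work-up). The C5=C10 alkene then opens the Lewis-acid-activated epoxide at C4 with inversion, so the (E)-CH2OTBS group is delivered stereospecifically to the equatorial position and C4 no longer depends on a radical conformation. The price is unselective proton loss from the C8 cation, so 8 must be separated from its 7-ene and 8(9)-ene isomers on AgNO3-impregnated silica. This fallback makes no compound outside the list (F0).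

**Step 6.** Acylation of the hindered C3-OH may be slow, and forcing it risks angelate-to-tiglate isomerisation. The fallback sets out from 8 and comes back at 10. It builds the angelate double bond on the substrate instead of transferring it. Steglich acylation of 8 with 2-[bis(2,2,2-trifluoroethoxy)phosphoryl]propanoic acid (DCC, DMAP, CH2Cl2) gives the phosphonopropanoate ester F1; this saturated acid cannot isomerise. Still–Gennari olefination of F1 (KN(SiMe3)2, 18-crown-6, THF, −78 °C, then acetaldehyde) gives the (Z)-2-methylbut-2-enoate 10 under kinetic control.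

**Step 2.** SeO2 may not discriminate well enough between the terminal and internal trisubstituted alkenes. The fallback sets out from 3 and comes back at 4. Terminal-selective bromohydrin formation (NBS, THF/H2O, 0 °C) gives the 14-bromo-15-hydroxy ester F2. K2CO3 in allyl alcohol closes it to the racemic terminal epoxide F3. HIO4·2H2O in THF/H2O cleaves this to the trisnor aldehyde F4. Wittig reaction with the stabilised ylide 2-(triphenylphosphoranylidene)propanal (toluene, 90 °C) gives the (14E)-enal F5. Luche reduction (NaBH4, CeCl3·7H2O, MeOH, 0 °C) returns 4 with the (E)-geometry secured.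

## Further compounds

F0 | step 5 | none | none
F1 | step 6 | prop-2-en-1-yl (3R,4S,5S,9R,10S,13E)-3-({2-[bis(2,2,2-trifluoroethoxy)phosphoryl]propanoyl}oxy)-18-{[tert-butyl(dimethyl)silyl]oxy}labda-8(17),13-dien-15-oate (epimers at the phosphonate carbon) | C=C1CC[C@H]2[C@@](C)(CC[C@@H](OC(=O)C(C)P(=O)(OCC(F)(F)F)OCC(F)(F)F)[C@]2(C)CO[Si](C)(C)C(C)(C)C)[C@@H]1CC/C(C)=C/C(=O)OCC=C
F2 | step 2 | prop-2-en-1-yl (2E,6E,10E)-14-bromo-15-hydroxy-3,7,11,15-tetramethylhexadeca-2,6,10-trienoate (racemic) | CC(C)(O)C(Br)CC/C(C)=C/CC/C(C)=C/CC/C(C)=C/C(=O)OCC=C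
F3 | step 2 | prop-2-en-1-yl (2E,6E,10E)-13-(3,3-dimethyloxiran-2-yl)-3,7,11-trimethyltrideca-2,6,10-trienoate (racemic) | CC1(C)OC1CC/C(C)=C/CC/C(C)=C/CC/C(C)=C/C(=O)OCC=C
F4 | step 2 | prop-2-en-1-yl (2E,6E,10E)-3,7,11-trimethyl-14-oxotetradeca-2,6,10-trienoate | O=CCC/C(C)=C/CC/C(C)=C/CC/C(C)=C/C(=O)OCC=C
F5 | step 2 | prop-2-en-1-yl (2E,6E,10E,14E)-3,7,11,15-tetramethyl-16-oxohexadeca-2,6,10,14-tetraenoate | O=C/C(C)=C/CC/C(C)=C/CC/C(C)=C/CC/C(C)=C/C(=O)OCC=C
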